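**Strategy.** The tetralol is cut at C3–C4. The feature exploited is that C1–C2–C3 of the saturated ring is a ketone-level three-carbon chain on C8a, storable as a 1-arylcyclopropanol (a strained homoenolate), while C4 carries a para-hydroxynaphthyl group and can therefore become a quinone methide carbon. In one operation a chiral Brønsted acid ionises a racemic diarylcarbinol and the cyclopropane σ-bond closes onto C4, forming the six-membered ring, the C1 ketone and the C4 stereocentre. The precursor is a triol: a 2-(1-hydroxycyclopropyl)-6-methoxyphenyl and a 4-hydroxy-5-methoxynaphthyl group on one carbinol carbon, assembled from an aryl dianion and a naphthaldehyde. A matched ketone reduction then sets C1.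

Key step: step 7

Numbering: atom labels C1–C8a are those of the tetralin ring of the target, which is the cis-(1S,4S) alcohol; primed labels belong to the naphthyl group.

Assumption: the phosphoric acid enantiomer used in step 7 is the one that gives the (S) configuration at C4.

**Step 1**
Reactants: 1 methyl 2-bromo-3-methoxybenzoate; 2 ethylmagnesium bromide
Product: 3 1-(2-bromo-3-methoxyphenyl)cyclopropan-1-ol
Conditions: EtMgBr (2.6 equiv, slow addition), Ti(OiPr)4 (20 mol %), THF, 0 °C → rt; then sat. aq NH4Cl
Reagents that add atoms: ethylmagnesium bromide, CC[Mg]Br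
Why: Kulinkovich cyclopropanation, in which the titanacyclopropane formed from the Grignard reagent and the titanium alkoxide acts as a 1,2-dicarbanion toward the ester, a reaction that tolerates ortho-bromoaryl esters and creates no stereocentre.

**Step 2**
Reactants: 4 8-methoxynaphthalen-1-ol
Product: 5 4-bromo-8-methoxynaphthalen-1-ol
Conditions: NBS (1.0 equiv), MeCN, −20 → 0 °C, dark
Reagents that add atoms: N-bromosuccinimide, O=C1CCC(=O)N1Br
Why: Electrophilic aromatic bromination with NBS in acetonitrile is para-selective for free 1-naphthols, and the free hydroxyl (made more electron-rich by its hydrogen bond to the peri methoxy oxygen) should direct substitution to C4 in preference to the positions activated by the methoxy group.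

**Step 3**
Reactants: 5 4-bromo-8-methoxynaphthalen-1-ol
Product: 6 [(4-bromo-8-methoxynaphthalen-1-yl)oxy](tert-butyl)dimethylsilane
Conditions: TBSOTf, 2,6-lutidine, CH2Cl2, 0 °C
Reagents that add atoms: tert-butyldimethylsilyl trifluoromethanesulfonate, CC(C)(C)[Si](C)(C)OS(=O)(=O)C(F)(F)F
Why: Silyl ether formation with the silyl triflate overcomes the peri hindrance and the internal hydrogen bond of the naphthol, and the masked oxygen keeps the later aldehyde electrophilic instead of a deactivated phenoxide.

**Step 4**
Reactants: 6 [(4-bromo-8-methoxynaphthalen-1-yl)oxy](tert-butyl)dimethylsilane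
Product: 8 4-[(tert-butyldimethylsilyl)oxy]-5-methoxy-1-naphthaldehyde, via aryllithium 7 (not isolated)
Conditions: n-BuLi (1.05 equiv), THF, −78 °C; DMF, −78 → 0 °C; then sat. aq NH4Cl
Reagents that add atoms: N,N-dimethylformamide, CN(C)C=O
Why: Bromine–lithium exchange followed by formylation with DMF (Bouveault-type aldehyde synthesis) fixes the formyl group exactly where the bromine stood, and the silyloxy group, being para to the lithiated carbon, cannot migrate to it.

**Step 5**
Reactants: 3 1-(2-bromo-3-methoxyphenyl)cyclopropan-1-ol; 8 4-[(tert-butyldimethylsilyl)oxy]-5-methoxy-1-naphthaldehyde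
Product: 10 racemic 1-{2-[{4-[(tert-butyldimethylsilyl)oxy]-5-methoxynaphthalen-1-yl}(hydroxy)methyl]-3-methoxyphenyl}cyclopropan-1-ol, via dilithio cyclopropanolate 9 (not isolated)
Conditions: 3, n-BuLi (2.1 equiv), THF, −78 °C; then 8, −78 → −40 °C; then sat. aq NH4Cl at −40 °C
Reagents that add atoms: none
Why: O-deprotonation followed by bromine–lithium exchange gives an alkoxide-bearing aryllithium (Parham-type dianion) that undergoes 1,2-addition to the non-enolisable aldehyde; leaving the cyclopropanol as its lithium alkoxide avoids an O-silyl group that could shift to the neighbouring lithiated carbon, and the carbinol centre is deliberately racemic because step 7 erases it.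

**Step 6**
Reactants: 10 racemic 1-{2-[{4-[(tert-butyldimethylsilyl)oxy]-5-methoxynaphthalen-1-yl}(hydroxy)methyl]-3-methoxyphenyl}cyclopropan-1-ol
Product: 11 racemic 4-{hydroxy[2-(1-hydroxycyclopropyl)-6-methoxyphenyl]methyl}-8-methoxynaphthalen-1-ol
Conditions: TBAF/AcOH (1:1, 1.1 equiv), THF, 0 °C; short filtration through Et3N-deactivated silica, used at once
Reagents that add atoms: none
Why: Fluoride cleavage of the aryl silyl ether, buffered with acetic acid so that neither naphthoxide-driven loss of hydroxide nor base-induced opening of the cyclopropanol can begin, should free the naphthol while the two alkyl hydroxyls stay untouched.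

**Step 7**
Reactants: 11 racemic 4-{hydroxy[2-(1-hydroxycyclopropyl)-6-methoxyphenyl]methyl}-8-methoxynaphthalen-1-ol
Product: 13 (S)-4-(4-hydroxy-5-methoxynaphthalen-1-yl)-5-methoxy-3,4-dihydronaphthalen-1(2H)-one, via naphthoquinone methide 12 (not isolated)
Conditions: TRIP (10 mol %, enantiomer chosen for the C4 configuration of 13), PhMe (0.02 M), 4 Å MS, 0 → 25 °C
Reagents that add atoms: none
Why: Proposed new method: the phosphoric acid should ionise the doubly benzylic carbinol of 11, which the para-hydroxyl of the naphthalene turns into quinone methide 12 held as a hydrogen-bonded ion pair, and the C1–C3 σ-bond of the adjacent cyclopropanol then attacks the exocyclic carbon C4 while the hydroxyl oxygen donates, so that C3–C4 forms, C1–C3 breaks, C1 becomes the aryl ketone and the naphthol is rearomatised. The closest known reaction types are phosphoric-acid-catalysed 1,6-additions to para-quinone methides made in situ from para-hydroxybenzylic alcohols, acid-promoted cyclisations of cyclopropanols onto oxocarbenium ions and C-alkylations of metal homoenolates, none of which combines an intramolecular closure with enantiocontrol at the electrophilic carbon. The ring C1–C2–C3–C4–C4a–C8a closes in a 6-exo-trig mode with respect to the exocyclic C4=C1′ bond, the attacking C3 being delivered through the five-atom array C3–C1–C8a–C4a–C4; this is geometrically open because the di-ortho-substituted benzene ring must stand roughly perpendicular to the quinone methide plane, which points one lobe of the C4 p-orbital at the cyclopropane. The C4 stereocentre is controlled by the chiral phosphate, which binds the quinone methide oxygen and the cyclopropanol OH at once and thereby decides on which face of planar C4 the cyclopropanol sits; both enantiomers of 11 give the same 12, so the racemate converges. The step needs C–C closure to win over O-closure and over protonolysis: any closure through oxygen to a spiro-phthalan would be reversible under the acid because the same stabilised cation re-forms, ring opening to the ketone cannot be reversed, either CH2 group of the cyclopropane leads to the same product, and a weak acid at low temperature in a non-polar solvent should keep protonation of the cyclopropane slow.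

**Step 8**
Reactants: 13 (S)-4-(4-hydroxy-5-methoxynaphthalen-1-yl)-5-methoxy-3,4-dihydronaphthalen-1(2H)-one
Product: 14 (1S,4S)-4-(4-hydroxy-5-methoxynaphthalen-1-yl)-5-methoxy-1,2,3,4-tetrahydronaphthalen-1-ol
Conditions: RuCl(p-cymene)[(S,S)-TsDPEN] (2 mol %), HCO2H/Et3N (5:2), DMF, 30 °C
Reagents that add atoms: none
Why: Noyori asymmetric transfer hydrogenation of an aryl ketone, in which the (S,S)-catalyst should give the (S)-carbinol by hydride delivery to the face anti to the C4 naphthyl group (held pseudoaxial by the peri C5 methoxy), so that catalyst and substrate control are matched and lead to the cis-(1S,4S) alcohol.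

**Compound list**
1 | methyl 2-bromo-3-methoxybenzoate | COC(=O)c1cccc(OC)c1Br | starting material
2 | ethylmagnesium bromide | CC[Mg]Br | starting material
3 | 1-(2-bromo-3-methoxyphenyl)cyclopropan-1-ol | COc1cccc(C2(O)CC2)c1Br | intermediate
4 | 8-methoxynaphthalen-1-ol | COc1cccc2cccc(O)c12 | starting material
5 | 4-bromo-8-methoxynaphthalen-1-ol | COc1cccc2c(Br)ccc(O)c12 | intermediate
6 | [(4-bromo-8-methoxynaphthalen-1-yl)oxy](tert-butyl)dimethylsilane | COc1cccc2c(Br)ccc(O[Si](C)(C)C(C)(C)C)c12 | intermediate
7 | {4-[(tert-butyldimethylsilyl)oxy]-5-methoxynaphthalen-1-yl}lithium (aryllithium, not isolated) | COc1cccc2c([Li])ccc(O[Si](C)(C)C(C)(C)C)c12 | intermediate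
8 | 4-[(tert-butyldimethylsilyl)oxy]-5-methoxy-1-naphthaldehyde | COc1cccc2c(C=O)ccc(O[Si](C)(C)C(C)(C)C)c12 | intermediate
9 | lithium 1-(2-lithio-3-methoxyphenyl)cyclopropan-1-olate (dilithio cyclopropanolate, not isolated) | COc1cccc(C2(O[Li])CC2)c1[Li] | intermediate
10 | racemic 1-{2-[{4-[(tert-butyldimethylsilyl)oxy]-5-methoxynaphthalen-1-yl}(hydroxy)methyl]-3-methoxyphenyl}cyclopropan-1-ol | COc1cccc(C2(O)CC2)c1C(O)c1ccc(O[Si](C)(C)C(C)(C)C)c2c(OC)cccc12 | intermediate
11 | racemic 4-{hydroxy[2-(1-hydroxycyclopropyl)-6-methoxyphenyl]methyl}-8-methoxynaphthalen-1-ol | COc1cccc(C2(O)CC2)c1C(O)c1ccc(O)c2c(OC)cccc12 | intermediate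
12 | 4-{(E)-[2-(1-hydroxycyclopropyl)-6-methoxyphenyl]methylidene}-8-methoxynaphthalen-1(4H)-one (naphthoquinone methide, aryl group anti to the peri position, not isolated) | COc1cccc(C2(O)CC2)c1/C=C1\C=CC(=O)c2c(OC)cccc12 | intermediate
13 | (S)-4-(4-hydroxy-5-methoxynaphthalen-1-yl)-5-methoxy-3,4-dihydronaphthalen-1(2H)-one | COc1cccc2c1[C@H](c1ccc(O)c3c(OC)cccc13)CCC2=O | intermediate
14 | (1S,4S)-4-(4-hydroxy-5-methoxynaphthalen-1-yl)-5-methoxy-1,2,3,4-tetrahydronaphthalen-1-ol (cis) | COc1cccc2c1[C@H](c1ccc(O)c3c(OC)cccc13)CC[C@@H]2O | target

**Step count.** Total: 8 steps. Longest linear sequence: 7 steps (4 → 5 → 6 → 8 → 10 → 11 → 13 → 14).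

**Steps most likely to fail**

Step 7. The cation may be captured only through the cyclopropanol oxygen without onward C–C closure, the cyclopropanol may be opened by protonation, or the closure may proceed with poor enantiofacial control. The fallback uses only known reactions, sets out from 4 and returns to the route at 14. Commercial 5-methoxy-3,4-dihydronaphthalen-1(2H)-one F1 is brominated at its benzylic C4 under Wohl–Ziegler conditions (NBS, AIBN, PhCF3, reflux) to racemic 4-bromo-5-methoxy-3,4-dihydronaphthalen-1(2H)-one F2. Friedel–Crafts alkylation of naphthol 4 with F2 (HFIP, 0 °C → rt), para to the free hydroxyl, should give the racemic tetralone F3. Transfer hydrogenation of F3 under the step 8 conditions is reagent-controlled at C1, so the (S)-ketone should give 14 and the (R)-ketone the trans-(1S,4R) alcohol F4; these are diastereomers and are separated by chromatography.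

Step 5. The aryllithium may be quenched by proton transfer before it adds, or the aggregated, di-ortho-substituted dianion may add too slowly to the peri-hindered aldehyde. The fallback sets out from 1 and 8 and returns at 10. Bromine–magnesium exchange on ester 1 (i-PrMgCl·LiCl, THF, −20 °C), addition of the arylmagnesium to 8 and lactonisation of the resulting alkoxide onto the neighbouring ester should give the racemic phthalide 3-{4-[(tert-butyldimethylsilyl)oxy]-5-methoxynaphthalen-1-yl}-4-methoxy-2-benzofuran-1(3H)-one F5. Kulinkovich cyclopropanation of this lactone (EtMgBr, Ti(OiPr)4, THF) opens the ring and should give diol 10 directly.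

Step 2. Bromination may occur at a position other than C4, or over-bromination or oxidation of the electron-rich naphthol may take over. The fallback removes the regiochemical choice by symmetry, sets out from 4 and returns at 8. O-Methylation (MeI, K2CO3, acetone) gives 1,8-dimethoxynaphthalene F6, whose two para positions are equivalent. Vilsmeier–Haack formylation (POCl3, DMF) gives 4,5-dimethoxy-1-naphthaldehyde F7. Nucleophilic demethylation with sodium ethanethiolate (DMF, 100 °C) removes the methyl group para to the formyl group to give 4-hydroxy-5-methoxy-1-naphthaldehyde F8. Silylation as in step 3 then gives 8.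

**Further compounds**
F1 | step 7 | 5-methoxy-3,4-dihydronaphthalen-1(2H)-one | COc1cccc2c1CCCC2=O
F2 | step 7 | racemic 4-bromo-5-methoxy-3,4-dihydronaphthalen-1(2H)-one | COc1cccc2c1C(Br)CCC2=O
F3 | step 7 | racemic 4-(4-hydroxy-5-methoxynaphthalen-1-yl)-5-methoxy-3,4-dihydronaphthalen-1(2H)-one | COc1cccc2c1C(c1ccc(O)c3c(OC)cccc13)CCC2=O
F4 | step 7 | (1S,4R)-4-(4-hydroxy-5-methoxynaphthalen-1-yl)-5-methoxy-1,2,3,4-tetrahydronaphthalen-1-ol (trans) | COc1cccc2c1[C@@H](c1ccc(O)c3c(OC)cccc13)CC[C@@H]2O
F5 | step 5 | racemic 3-{4-[(tert-butyldimethylsilyl)oxy]-5-methoxynaphthalen-1-yl}-4-methoxy-2-benzofuran-1(3H)-one | COc1cccc2C(=O)OC(c3ccc(O[Si](C)(C)C(C)(C)C)c4c(OC)cccc34)c12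
F6 | step 2 | 1,8-dimethoxynaphthalene | COc1cccc2cccc(OC)c12
F7 | step 2 | 4,5-dimethoxy-1-naphthaldehyde | COc1ccc(C=O)c2cccc(OC)c12
F8 | step 2 | 4-hydroxy-5-methoxy-1-naphthaldehyde | COc1cccc2c(C=O)ccc(O)c12
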